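C1 is the lactone carbonyl, C4 the lactone quaternary carbon, C5 the oxolane CH, C8 the oxolane quaternary carbon and C15 the CH2 on the furan.
Cuts: first lactone O–C1 (back to a tert-butyl ester). Then oxolane O–C5 (back to a 4,5-epoxide and a free C8–OH). Then C7–C8 together with C8–O, which leaves a C1–C7 boronic ester and a C8–C15 carbamate.
Enabling feature: C8, the quaternary carbon of the oxolane ring, carries O, CH3 and the E-C9=C10 alkenyl arm. This is the pattern of a secondary allylic alcohol with C7 in place of H, so a metalated carbamate of that alcohol can accept C7 from boron.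
Forward order: the two fragments are built separately and joined at C7–C8 without ring formation. The oxolane then closes (5-exo at C5), and the γ-lactone closes last.
Stereochemistry: C8 comes from commercial (S)-but-3-yn-2-ol and is carried stereospecifically through the 1,2-shift. C4 and C5 come from a Shi epoxidation of a Johnson–Claisen E-alkene (C5 inverted, C4 retained on ring closure). E-C12=C13 comes from a stabilised ylide and E-C9=C10 from trans-hydroalumination.

Key step: step 16

Remark: the L-fructose-derived enantiomer of the Shi ketone is treated as an available catalyst (accessible from L-sorbose), and 1, 3, 11 and 18 are taken as purchased.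

Step 1
Reactants: 1 3-[(tert-butyldimethylsilyl)oxy]propanal
Product: 2 5-[(tert-butyldimethylsilyl)oxy]-2-methylpent-1-en-3-ol (racemic)
Conditions: isopropenylMgBr, THF, −78 → 0 °C; aq. NH4Cl
Reagents that add atoms: isopropenylmagnesium bromide, C=C(C)[Mg]Br
Why: Grignard 1,2-addition to an unhindered aldehyde brings in C3, C4 and the C4 methyl group, and the new carbinol centre may stay racemic because the sigmatropic shift of step 2 turns it into an sp2 carbon.

Step 2
Reactants: 2 5-[(tert-butyldimethylsilyl)oxy]-2-methylpent-1-en-3-ol, 3 triethyl orthoacetate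
Product: 5 ethyl (4E)-7-[(tert-butyldimethylsilyl)oxy]-4-methylhept-4-enoate, via mixed ketene acetal 4 (not isolated)
Conditions: MeC(OEt)3 (excess), EtCO2H (cat.), 140 °C, EtOH distilled off
Reagents that add atoms: none
Why: In this Johnson–Claisen rearrangement, acid-catalysed alcohol exchange and loss of ethanol give ketene acetal 4, whose chair transition state with the CH2CH2OTBS chain equatorial forms C2–C3 and the E-configured C4=C5 alkene.

Step 3
Reactants: 5 ethyl (4E)-7-[(tert-butyldimethylsilyl)oxy]-4-methylhept-4-enoate
Product: 6 tert-butyl (4E)-7-[(tert-butyldimethylsilyl)oxy]-4-methylhept-4-enoate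
Conditions: KOtBu (20 mol %), tBuOAc (solvent), rt, slight vacuum
Reagents that add atoms: tert-butyl acetate, CC(=O)OC(C)(C)C
Why: Alkoxide-catalysed ester interchange, driven by the excess of tert-butyl acetate and removal of the more volatile ethyl acetate, installs the hindered ester that must later face an organolithium, and silyl ether and alkene are inert to it.

Step 4
Reactants: 6 tert-butyl (4E)-7-[(tert-butyldimethylsilyl)oxy]-4-methylhept-4-enoate
Product: 7 tert-butyl (4E)-7-hydroxy-4-methylhept-4-enoate
Conditions: TBAF, THF, 0 °C → rt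
Reagents that add atoms: none
Why: Fluoride-induced desilylation is driven by the strong Si–F bond and leaves the tert-butyl ester and the alkene untouched.

Step 5
Reactants: 7 tert-butyl (4E)-7-hydroxy-4-methylhept-4-enoate
Product: 8 tert-butyl (4E)-7-bromo-4-methylhept-4-enoate
Conditions: CBr4, PPh3, CH2Cl2, 0 °C
Reagents that add atoms: tetrabromomethane, BrC(Br)(Br)Br
Why: The Appel reaction converts the primary alcohol by SN2 displacement of an alkoxyphosphonium ion under neutral conditions, and a bromide, unlike an iodide or a boronic ester, tolerates the oxidant of step 6.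

Step 6
Reactants: 8 tert-butyl (4E)-7-bromo-4-methylhept-4-enoate
Product: 9 tert-butyl 3-[(2S,3S)-3-(2-bromoethyl)-2-methyloxiran-2-yl]propanoate
Conditions: ent-Shi ketone (30 mol %), Oxone, K2CO3, Bu4NHSO4 (cat.), Na2B4O7/Na2EDTA buffer, MeCN–DMM, 0 °C
Reagents that add atoms: potassium peroxymonosulfate (active part of Oxone), [K+].[O-]S(=O)(=O)OO
Why: In the Shi epoxidation the chiral dioxirane transfers oxygen through a spiro transition state to one face of the E-trisubstituted alkene, so syn addition fixes the relative configuration and the L-fructose-derived ketone fixes the absolute (4S,5S) configuration, the mirror image of the (R,R) sense of the D-fructose ketone.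

Step 7
Reactants: 9 tert-butyl 3-[(2S,3S)-3-(2-bromoethyl)-2-methyloxiran-2-yl]propanoate
Product: 10 tert-butyl 3-{(2S,3S)-2-methyl-3-[2-(4,4,5,5-tetramethyl-1,3,2-dioxaborolan-2-yl)ethyl]oxiran-2-yl}propanoate
Conditions: B2pin2, CuI (10 mol %), PPh3 (13 mol %), LiOMe, DMF, rt
Reagents that add atoms: bis(pinacolato)diboron, CC1(C)OB(OC1(C)C)B1OC(C)(C)C(C)(C)O1
Why: Copper-catalysed borylation of a primary alkyl bromide by a boryl-copper species runs at room temperature, is expected to spare the hindered trisubstituted epoxide and the tert-butyl ester, and touches neither stereocentre.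

Step 8
Reactants: 11 furan-3-carbaldehyde
Product: 12 ethyl (2E)-3-(furan-3-yl)prop-2-enoate
Conditions: Ph3P=CHCO2Et, CH2Cl2, rt
Reagents that add atoms: ethyl (triphenylphosphoranylidene)acetate, CCOC(=O)C=P(c1ccccc1)(c1ccccc1)c1ccccc1
Why: Wittig olefination with a stabilised ylide adds C14 and C13 cleanly, and the alkene geometry is irrelevant because the double bond is saturated next.

Step 9
Reactants: 12 ethyl (2E)-3-(furan-3-yl)prop-2-enoate
Product: 13 ethyl 3-(furan-3-yl)propanoate
Conditions: H2 (1 atm), 5% Pd/C, EtOAc, rt, stopped after one equivalent of H2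
Reagents that add atoms: none
Why: Catalytic hydrogenation takes the unhindered conjugated alkene much faster than the aromatic furan, so interrupting the uptake after one equivalent should give the saturated ester.

Step 10
Reactants: 13 ethyl 3-(furan-3-yl)propanoate
Product: 15 ethyl (2E)-5-(furan-3-yl)-2-methylpent-2-enoate, via 3-(furan-3-yl)propanal 14 (not isolated)
Conditions: DIBAL-H (1.0 equiv), CH2Cl2, −78 °C; then Ph3P=C(Me)CO2Et, −78 °C → rt; Rochelle salt
Reagents that add atoms: ethyl 2-(triphenylphosphoranylidene)propanoate, CCOC(=O)C(C)=P(c1ccccc1)(c1ccccc1)c1ccccc1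
Why: Partial DIBAL-H reduction halts at the aluminium hemiacetal at −78 °C, and the volatile aldehyde 14 released on warming is caught in the same flask by the stabilised α-methyl ylide in an E-selective Wittig reaction that sets the C12=C13 geometry.

Step 11
Reactants: 15 ethyl (2E)-5-(furan-3-yl)-2-methylpent-2-enoate
Product: 16 (2E)-5-(furan-3-yl)-2-methylpent-2-en-1-ol
Conditions: DIBAL-H (2.2 equiv), CH2Cl2, −78 → 0 °C; Rochelle salt
Reagents that add atoms: none
Why: 1,2-Reduction of an enoate with two equivalents of DIBAL-H gives the allylic alcohol without changing the alkene geometry or touching the furan.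

Step 12
Reactants: 16 (2E)-5-(furan-3-yl)-2-methylpent-2-en-1-ol
Product: 17 3-[(3E)-5-bromo-4-methylpent-3-en-1-yl]furan
Conditions: CBr4, PPh3, CH2Cl2, −20 → 0 °C, used promptly
Reagents that add atoms: tetrabromomethane, BrC(Br)(Br)Br
Why: The Appel reaction gives the primary allylic bromide under neutral conditions without allylic transposition, E/Z scrambling or damage to the acid-sensitive furan.

Step 13
Reactants: 17 3-[(3E)-5-bromo-4-methylpent-3-en-1-yl]furan, 18 (S)-but-3-yn-2-ol
Product: 19 (2S,6E)-9-(furan-3-yl)-6-methylnon-6-en-3-yn-2-ol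
Conditions: CuI (10 mol %), K2CO3, Bu4NCl, DMF, rt
Reagents that add atoms: none
Why: Copper(I)-catalysed alkynylation of a primary allylic bromide takes place at the unhindered CH2 terminus, forms C10–C11, tolerates the free hydroxyl and leaves the purchased C8 stereocentre untouched.

Step 14
Reactants: 19 (2S,6E)-9-(furan-3-yl)-6-methylnon-6-en-3-yn-2-ol
Product: 20 (2S,3E,6E)-9-(furan-3-yl)-6-methylnona-3,6-dien-2-ol
Conditions: Red-Al, THF, 0 °C → rt; aq. Rochelle salt
Reagents that add atoms: none
Why: Hydroxyl-directed trans-hydroalumination of the propargylic alcohol with Red-Al followed by protonolysis gives only the E-C9=C10 allylic alcohol, while the isolated alkene, the furan and the carbinol centre are inert to the hydride.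

Step 15
Reactants: 20 (2S,3E,6E)-9-(furan-3-yl)-6-methylnona-3,6-dien-2-ol
Product: 21 (2S,3E,6E)-9-(furan-3-yl)-6-methylnona-3,6-dien-2-yl N,N-diisopropylcarbamate
Conditions: iPr2NCOCl, Et3N, DMAP (cat.), toluene, 90 °C
Reagents that add atoms: N,N-diisopropylcarbamoyl chloride, CC(C)N(C(C)C)C(=O)Cl
Why: O-Carbamoylation acylates oxygen without breaking the C8–O bond, so the S configuration is kept, and it installs the group that serves as director and leaving group in step 16.

Step 16
Reactants: 21 (2S,3E,6E)-9-(furan-3-yl)-6-methylnona-3,6-dien-2-yl N,N-diisopropylcarbamate, 10 tert-butyl 3-{(2S,3S)-2-methyl-3-[2-(4,4,5,5-tetramethyl-1,3,2-dioxaborolan-2-yl)ethyl]oxiran-2-yl}propanoate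
Product: 25 tert-butyl 3-{(2S,3S)-3-[(3R,4E,7E)-10-(furan-3-yl)-3-hydroxy-3,7-dimethyldeca-4,7-dien-1-yl]-2-methyloxiran-2-yl}propanoate, via lithiated carbamate 22 (not isolated), via boronate complex 23 (not isolated), via tertiary allylic boronic ester 24 (not isolated)
Conditions: 21 (1.2 equiv), sBuLi (1.15 equiv), TMEDA, Et2O, −78 °C; 10 (1.0 equiv) in Et2O, −78 °C, then → rt; then H2O2, aq. NaOH, THF, 0 °C
Reagents that add atoms: hydrogen peroxide, OO
Why: sBuLi·TMEDA docks on the carbamate carbonyl and removes the adjacent C8–H with retention, leaving the chelated allyllithium 22, which keeps its configuration at −78 °C and adds through its α-carbon, on the lithium-bearing face, to the vacant boron orbital of 10 to give ate complex 23. On warming, the C7–B bond that lies antiperiplanar to C8–OCb shifts from boron to C8 and drives out the carbamate with inversion (stereospecific 1,2-metallate rearrangement, new C7–C8 bond), and alkaline peroxide then replaces boron in 24 by oxygen with retention (new C8–O bond), so that the net result is formal replacement of the carbinol hydrogen of 21 by C7 with retention, (8S)-21 giving (8R)-25. The closest known reaction type is the lithiation–borylation–oxidation of enantioenriched secondary allylic N,N-diisopropylcarbamates with primary alkyl pinacol boronic esters, which gives tertiary allylic alcohols. No ring is closed, and the single new stereocentre C8 is controlled only by the configuration of 21, which goes back to alcohol 18, while C4 and C5 of 10 are spectators. The step needs site-selective metalation (C8–H rather than the doubly allylic C11–H2 or furan C2–H) and α- rather than γ-borylation; the first is secured by the proximity effect of the carbamate together with a slight deficit of base at −78 °C, the second by lithium chelation at C8 and the bulk of the pinacol ester. It also needs chemoselectivity within 10, which rests on boron capturing the hindered carbanion faster than it can add to or enolise the tert-butyl ester or open the trisubstituted epoxide, and on the absence of any Lewis acid promoter during the shift.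

Step 17
Reactants: 25 tert-butyl 3-{(2S,3S)-3-[(3R,4E,7E)-10-(furan-3-yl)-3-hydroxy-3,7-dimethyldeca-4,7-dien-1-yl]-2-methyloxiran-2-yl}propanoate
Product: 26 tert-butyl (4S)-4-{(2R,5R)-5-[(1E,4E)-7-(furan-3-yl)-4-methylhepta-1,4-dien-1-yl]-5-methyloxolan-2-yl}-4-hydroxypentanoate
Conditions: CSA (10 mol %), CH2Cl2, −20 → 0 °C; Et3N quench
Reagents that add atoms: none
Why: Acid-catalysed intramolecular opening of a 4,5-epoxy alcohol follows the kinetically preferred 5-exo-tet path, the C8 hydroxyl attacking C5 from the rear with inversion (5S to 5R) while the C4–O bond is kept, as in the closure of epoxylinalool-type substrates to 2,2,5-trisubstituted oxolanes under weak acid.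

Step 18
Reactants: 26 tert-butyl (4S)-4-{(2R,5R)-5-[(1E,4E)-7-(furan-3-yl)-4-methylhepta-1,4-dien-1-yl]-5-methyloxolan-2-yl}-4-hydroxypentanoate
Product: 27 (5S)-5-{(2R,5R)-5-[(1E,4E)-7-(furan-3-yl)-4-methylhepta-1,4-dien-1-yl]-5-methyloxolan-2-yl}-5-methyloxolan-2-one (CNP0387598.1)
Conditions: KOtBu (20 mol %), THF, 0 °C; aq. NH4Cl
Reagents that add atoms: none
Why: Alkoxide-catalysed intramolecular transesterification (5-exo-trig lactonisation) is favoured by the fully substituted C4 and the release of tert-butanol, breaks no bond at a stereocentre and avoids the strong acid that would endanger the furan and the allylic C8–O bond.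

Compound list
1 | 3-[(tert-butyldimethylsilyl)oxy]propanal | O=CCCO[Si](C)(C)C(C)(C)C | starting material
2 | 5-[(tert-butyldimethylsilyl)oxy]-2-methylpent-1-en-3-ol (racemic) | C=C(C)C(O)CCO[Si](C)(C)C(C)(C)C | intermediate
3 | triethyl orthoacetate | CCOC(C)(OCC)OCC | starting material
4 | 5-[(tert-butyldimethylsilyl)oxy]-3-[(1-ethoxyethenyl)oxy]-2-methylpent-1-ene (racemic mixed ketene acetal) | C=C(C)C(CCO[Si](C)(C)C(C)(C)C)OC(=C)OCC | intermediate
5 | ethyl (4E)-7-[(tert-butyldimethylsilyl)oxy]-4-methylhept-4-enoate | CCOC(=O)CC/C(C)=C/CCO[Si](C)(C)C(C)(C)C | intermediate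
6 | tert-butyl (4E)-7-[(tert-butyldimethylsilyl)oxy]-4-methylhept-4-enoate | CC(C)(C)OC(=O)CC/C(C)=C/CCO[Si](C)(C)C(C)(C)C | intermediate
7 | tert-butyl (4E)-7-hydroxy-4-methylhept-4-enoate | CC(C)(C)OC(=O)CC/C(C)=C/CCO | intermediate
8 | tert-butyl (4E)-7-bromo-4-methylhept-4-enoate | CC(C)(C)OC(=O)CC/C(C)=C/CCBr | intermediate
9 | tert-butyl 3-[(2S,3S)-3-(2-bromoethyl)-2-methyloxiran-2-yl]propanoate | BrCC[C@@H]1O[C@@]1(C)CCC(=O)OC(C)(C)C | intermediate
10 | tert-butyl 3-{(2S,3S)-2-methyl-3-[2-(4,4,5,5-tetramethyl-1,3,2-dioxaborolan-2-yl)ethyl]oxiran-2-yl}propanoate | CC1(C)OB(CC[C@@H]2O[C@@]2(C)CCC(=O)OC(C)(C)C)OC1(C)C | intermediate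
11 | furan-3-carbaldehyde | O=Cc1ccoc1 | starting material
12 | ethyl (2E)-3-(furan-3-yl)prop-2-enoate | CCOC(=O)/C=C/c1ccoc1 | intermediate
13 | ethyl 3-(furan-3-yl)propanoate | CCOC(=O)CCc1ccoc1 | intermediate
14 | 3-(furan-3-yl)propanal | O=CCCc1ccoc1 | intermediate
15 | ethyl (2E)-5-(furan-3-yl)-2-methylpent-2-enoate | C/C(=C\CCc1ccoc1)C(=O)OCC | intermediate
16 | (2E)-5-(furan-3-yl)-2-methylpent-2-en-1-ol | C/C(=C\CCc1ccoc1)CO | intermediate
17 | 3-[(3E)-5-bromo-4-methylpent-3-en-1-yl]furan | C/C(=C\CCc1ccoc1)CBr | intermediate
18 | (S)-but-3-yn-2-ol | C#C[C@H](C)O | starting material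
19 | (2S,6E)-9-(furan-3-yl)-6-methylnon-6-en-3-yn-2-ol | C/C(=C\CCc1ccoc1)CC#C[C@H](C)O | intermediate
20 | (2S,3E,6E)-9-(furan-3-yl)-6-methylnona-3,6-dien-2-ol | C/C(=C\CCc1ccoc1)C/C=C/[C@H](C)O | intermediate
21 | (2S,3E,6E)-9-(furan-3-yl)-6-methylnona-3,6-dien-2-yl N,N-diisopropylcarbamate | C/C(=C\CCc1ccoc1)C/C=C/[C@H](C)OC(=O)N(C(C)C)C(C)C | intermediate
22 | (S)-configured C8-lithiated carbamate (Li in place of the C8–H of 21) | C/C(=C\CCc1ccoc1)C/C=C/[C@]([Li])(C)OC(=O)N(C(C)C)C(C)C | intermediate
23 | lithium boronate (ate) complex of 22 and 10, boron bound to C8 and C7 | C/C(=C\CCc1ccoc1)C/C=C/[C@]([B-]1(CC[C@@H]2O[C@@]2(C)CCC(=O)OC(C)(C)C)OC(C)(C)C(C)(C)O1)(C)OC(=O)N(C(C)C)C(C)C.[Li+] | intermediate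
24 | tert-butyl 3-{(2S,3S)-3-[(3S,4E,7E)-10-(furan-3-yl)-3,7-dimethyl-3-(4,4,5,5-tetramethyl-1,3,2-dioxaborolan-2-yl)deca-4,7-dien-1-yl]-2-methyloxiran-2-yl}propanoate | C/C(=C\CCc1ccoc1)C/C=C/[C@@](B1OC(C)(C)C(C)(C)O1)(C)CC[C@@H]2O[C@@]2(C)CCC(=O)OC(C)(C)C | intermediate
25 | tert-butyl 3-{(2S,3S)-3-[(3R,4E,7E)-10-(furan-3-yl)-3-hydroxy-3,7-dimethyldeca-4,7-dien-1-yl]-2-methyloxiran-2-yl}propanoate | C/C(=C\CCc1ccoc1)C/C=C/[C@@](O)(C)CC[C@@H]1O[C@@]1(C)CCC(=O)OC(C)(C)C | intermediate
26 | tert-butyl (4S)-4-{(2R,5R)-5-[(1E,4E)-7-(furan-3-yl)-4-methylhepta-1,4-dien-1-yl]-5-methyloxolan-2-yl}-4-hydroxypentanoate | C/C(=C\CCc1ccoc1)C/C=C/[C@@]1(C)CC[C@H]([C@](O)(C)CCC(=O)OC(C)(C)C)O1 | intermediate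
27 | (5S)-5-{(2R,5R)-5-[(1E,4E)-7-(furan-3-yl)-4-methylhepta-1,4-dien-1-yl]-5-methyloxolan-2-yl}-5-methyloxolan-2-one | C/C(=C\CCc1ccoc1)C/C=C/[C@@]1(C)CC[C@H]([C@]2(C)CCC(=O)O2)O1 | target

Total step count: 18.
Longest linear sequence: 11 steps (steps 8–18, from 11). The boronate branch takes 7 steps (steps 1–7, from 1).

Steps most likely to fail

1. Step 16.
- What may go wrong: metalation may stray from C8–H to furan C2–H or to the doubly allylic C11–H2. Boron may be taken up at the γ-carbon C10. Ate-complex formation may also be reversible and erode the configurational purity.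
- Fallback (sets out from 18, 10 and 17, returns at 25): the C7–C8 shift is run on a truncated carbamate that has neither furan nor skipped diene, and the side chain is attached afterwards by olefin metathesis.
- Carbamoylation of 18 as in step 15 would give (S)-but-3-yn-2-yl N,N-diisopropylcarbamate F1. Semihydrogenation over Lindlar catalyst would then give (S)-but-3-en-2-yl N,N-diisopropylcarbamate F2.
- Lithiation of F2 and borylation with 10 under the conditions of step 16 would lead through the tertiary allylic boronic ester F3. Oxidation in the same flask would give the vinyl carbinol F4.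
- Separately, copper-catalysed coupling of 17 with vinylmagnesium bromide (CuI cat., THF, −30 °C) would give 3-[(3E)-4-methylhepta-3,6-dien-1-yl]furan F5.
- Cross metathesis of F4 with F5 (Hoveyda–Grubbs second-generation catalyst, CH2Cl2, 40 °C) should form the E-C9=C10 bond and give 25. The vinyl group on the quaternary carbinol does not homodimerise, and the trisubstituted alkene is inert.

2. Step 17.
- What may go wrong: the protonated epoxide may open at the tertiary C4, either by 6-endo attack of the C8 hydroxyl or by attack of the ester carbonyl with inversion at C4. Acid may also ionise the tertiary allylic C8–OH.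
- Fallback (sets out from 25, returns at 27): the nucleophile is activated instead of the electrophile.
- Deprotonation of 25 with KH in THF (0 °C → rt, 18-crown-6 if needed) should let the C8 alkoxide open the unactivated epoxide in a pure SN2 manner at the less substituted C5 (5-exo-tet, inversion).
- Without protonation C4 gains no cationic character, so the ester carbonyl cannot compete.
- The C4 alkoxide released then expels tert-butoxide and closes the lactone in the same flask, so steps 17 and 18 merge.
- The path runs only through the alkoxide of 26 and makes no compound outside the list (F0).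

3. Step 6.
- What may go wrong: the dioxirane may discriminate poorly between the alkene faces. The ketone may decay by Baeyer–Villiger oxidation, so that uncatalysed, non-selective epoxidation by Oxone takes over. The supply of the unnatural ketone enantiomer is a further weakness.
- Fallback (sets out from 7, returns at 9): oxygen is delivered under direction of the homoallylic hydroxyl instead of by a free dioxirane.
- Vanadium-catalysed asymmetric epoxidation of 7 would use VO(OiPr)3, a C2-symmetric chiral bishydroxamic acid ligand of the enantiomeric series that delivers the (4S,5S) epoxide, and cumene hydroperoxide in toluene at 0 °C. It would give tert-butyl 3-[(2S,3S)-3-(2-hydroxyethyl)-2-methyloxiran-2-yl]propanoate F6.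
- F6 is kept away from acid and converted by an imidazole-buffered Appel bromination (CBr4, PPh3, CH2Cl2, 0 °C) into 9.

Further compounds
F1 | step 16 | (S)-but-3-yn-2-yl N,N-diisopropylcarbamate | C#C[C@H](C)OC(=O)N(C(C)C)C(C)C
F2 | step 16 | (S)-but-3-en-2-yl N,N-diisopropylcarbamate | C=C[C@H](C)OC(=O)N(C(C)C)C(C)C
F3 | step 16 | tert-butyl 3-{(2S,3S)-2-methyl-3-[(3S)-3-methyl-3-(4,4,5,5-tetramethyl-1,3,2-dioxaborolan-2-yl)pent-4-en-1-yl]oxiran-2-yl}propanoate | C=C[C@@](B1OC(C)(C)C(C)(C)O1)(C)CC[C@@H]2O[C@@]2(C)CCC(=O)OC(C)(C)C
F4 | step 16 | tert-butyl 3-{(2S,3S)-3-[(3R)-3-hydroxy-3-methylpent-4-en-1-yl]-2-methyloxiran-2-yl}propanoate | C=C[C@@](O)(C)CC[C@@H]1O[C@@]1(C)CCC(=O)OC(C)(C)C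
F5 | step 16 | 3-[(3E)-4-methylhepta-3,6-dien-1-yl]furan | C/C(=C\CCc1ccoc1)CC=C
F0 | step 17 | none | none
F6 | step 6 | tert-butyl 3-[(2S,3S)-3-(2-hydroxyethyl)-2-methyloxiran-2-yl]propanoate | OCC[C@@H]1O[C@@]1(C)CCC(=O)OC(C)(C)C
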